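## Analysis of the target

Propolis-benzofuran A is a 3,4-dihydro-2H-pyran (O1, C2–C6). It carries a 4-hydroxy-3-methoxyphenyl group on C2, an acetoxymethyl group on C3 and a 6-acetyl-5-hydroxy-1-benzofuran-2-yl group on C5. C5=C6 is an enol ether conjugated with the benzofuran. The two stereocentres are neighbours, C2 (R) and C3 (S), and their substituents are trans, both pseudo-equatorial on the half-chair. The sensitive groups are the enol ether (acid), the primary acetate (base, hydride), the aryl methyl ketone (hydride, ylides), the two phenols, and the C2–O1 bond, which is para-hydroxybenzylic and can open through a quinone methide once the phenol is free and deprotonated. The synthesis is hard for three reasons: the enol ether bears a heteroaryl group on C5 and has no carbonyl to build it from; C2 must be set absolutely and C3 relative to it; and the acetyl group must pass every nucleophilic step. The strategy rests on the sequence O1–C2(aryl)–C3 with the aryl-bearing C5 two atoms further on. These six ring atoms are those of a 2-furyl(aryl)carbinol after oxidative ring expansion: carbinol oxygen to O1, carbinol carbon to C2, furan C2 to C3, furan C4 with its benzofuran to C5, furan C5 to C6.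

## Retrosynthetic reasoning

26 from 25. The two phenols are unmasked last. While they are silylated, no phenoxide para to C2 can push open the C2–O1 bond, and a buffered desilylation spares the acetate and the enol ether.

25 from 24. The C5=C6 double bond is traced to a C6 acetal with hydrogen on C5. Only C5 carries a hydrogen next to C6, so loss of the anomeric alkoxy group can give one alkene only, and that alkene is conjugated with the benzofuran. The acetate is already in place so that no free hydroxyl can trap the C6 cation.

24 from 23 from 22. The acetate comes from the primary alcohol and the alcohol from an aldehyde on C3. The aldehyde is chosen because it is the one oxidation level at which C3 can be equilibrated to the trans (diequatorial) isomer, and because it can be reduced in the presence of the aryl ketone.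

22 from 20 from 19. The exocyclic C–C bond at C3 is cut. A one-carbon Wittig homologation of the C3 ketone 19 through enol ether 20 supplies the formyl carbon exactly where the ring expansion leaves a carbonyl group.

19 from 18 from 17. The C4–C5 bond of 19 is the saturated form of the enone in 18. The lactol 17 is first capped as acetal 18, because after saturation a free lactol would open to a 1,4-keto-aldehyde that can cyclodehydrate to a furan and that would also consume the ylide.

17 from 15. The O1–C6 bond and the pyranone ring are cut. This is the oxidative ring expansion of carbinol 15. It turns a flat, easily made heteroaromatic into the ring with all six atoms, the C5 substituent and the right oxygenation at C3 and C6, and it keeps the carbinol configuration as C2.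

15 from 10 and 12. The bond between the carbinol carbon and the guaiacyl ring is cut. A catalytic enantioselective aryl transfer from the zinc reagent made from 12 to aldehyde 10 sets the only stereocentre that is bought with a chiral reagent, and an organozinc leaves the acetyl ketone alone.

10 from 9 from 4 and 7. The benzofuran is cut at C2–C3 and at O1–C2. Alkyne 4 and ortho-bromophenol 7 are joined by cross-coupling, and the phenol closes on the alkyne. The hydroxyl para to the ring-closing one is hydrogen-bonded to the acetyl group, stays out, and becomes the 5-hydroxyl of 9; it is silylated to give 10.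

4 from 3 from 1 and 2; 7 from 6 from 5; 12 from 11. The alkyne is put on bromofuran 1 with silylacetylene 2 and uncapped. The acetyl group is put on 5 para to bromine and both methyl ethers are cleaved. Phenol 11 is silylated.

## Alternatives that were turned down

Alternative 1: The benzofuran is made last by cutting its C2'=C3' bond. The precursor is the phosphonium ester A2: the aryl ester of the finished dihydropyran-5-carboxylic acid with a phenol that carries an ortho-CH2PPh3 group. A tertiary amine would form the benzylic ylide, which adds to the neighbouring ester carbonyl and loses phosphine oxide, giving A1, the target silylated only on the guaiacyl oxygen.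
- For it: the acetyl group arrives with the last fragment and never meets a hydride or an ylide aimed elsewhere. The enol ether travels as a vinylogous carbonate, which is much less acid-labile. One deprotection remains after the key step. On these three points it is stronger than the chosen route.
- Against it: the carbonyl under attack is deactivated by O1 through C5=C6. The ylide shares its ring with an aryl methyl ketone that is itself a Wittig partner. Above all, the disconnection leaves the dihydropyran untouched: ring, C2 and C3 must come from a separate enantioselective synthesis of the acid, so the total count is not lower.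
- In its place the chosen route makes the ring, its oxygenation and the C5–aryl bond from one furan in one step.

Alternative 2: C4–C5 is cut next to a lactone carbonyl at C6. The precursor A4 is the benzofuran-2-ylacetate of the C2 carbinol, whose neighbouring carbon carries both CH2–O arms as a six-membered cyclic sulfate. The ester enolate, made with a silylamide base, would open one arm (6-exo-tet) and give lactone A3 with the other arm as a sulfate monoester.
- For it: the C3 branch is present from the start at the right oxidation level. C2 is never alpha to a carbonyl and cannot epimerise. C3 is set in the ring-forming step. On these points it is stronger.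
- Against it: the two arms are diastereotopic and differ only through competing chair transition states, so the trans outcome is a preference and not a certainty. The lactone must then be reduced part-way and dehydrated in the presence of the acetyl ketone, a harder discrimination than aldehyde against ketone. A4 needs its own enantioselective synthesis of a carbinol bearing a 1,3-diol, plus sulfate formation.
- In its place the chosen route takes the absolute configuration from one catalytic addition to a simple aldehyde and the relative configuration from an equilibrium.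

Alternative 3: C5–C6 and O1–C6 are cut, and C6 comes from synthesis gas. The precursor A6 is the open-chain (E)-alkene with the C2 hydroxyl and the C3 acetoxymethyl group already in place. A rhodium carbonyl catalyst with a bulky phosphite would add hydrogen to C4 and a formyl group to the benzylic C5, and the C2 hydroxyl would capture the aldehyde as lactol A5, one dehydration from the target.
- For it: the endgame is the shortest of all, the phenols could in principle stay free, and acetyl and acetate are tolerated. Both stereocentres are set in the open chain. On step economy after ring closure and on C3 it is stronger.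
- Against it: branched selectivity is reliable for terminal vinylarenes, but this alkene is 1,2-disubstituted and slower. A formyl group on C4 would also be trapped, as a five-membered lactol. Reversible Rh–H addition and beta-hydride elimination can move the double bond to C3=C4 and erase the allylic C3 stereocentre.
- In its place the chosen route fixes the connectivity of all six ring atoms in the starting furan, so its key step needs chemoselectivity only.

Key step: step 9

## Remarks and assumptions

- TBS = tert-butyldimethylsilyl; TBSO = tert-butyldimethylsilyloxy.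
- Assumption: compounds 1, 2, 5 and 11 are taken as commercial.
- Assumption: (−)-MIB, (2S)-3-exo-morpholinoisoborneol, is taken to send the aryl group to the Si face of aldehyde 10, the sense it shows with alkylzinc reagents; if the sense were opposite, (+)-MIB would be used.
- C5 and C6 of compounds 17 to 24 are mixtures of configurations; both carbons become sp2 in step 16.

## Route

Step 1
Reactants: 1 4-bromofuran-2-carbaldehyde; 2 ethynyltrimethylsilane
Product: 3 4-[(trimethylsilyl)ethynyl]furan-2-carbaldehyde
Conditions: PdCl2(PPh3)2 (3 mol%), CuI (5 mol%), i-Pr2NH, THF, 50 °C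
Reagents that add atoms: none
Why: Sonogashira coupling; the formyl group makes the bromofuran electron-poor enough for oxidative addition to zerovalent palladium, and the silyl cap prevents double coupling and diyne formation.

Step 2
Reactants: 3 4-[(trimethylsilyl)ethynyl]furan-2-carbaldehyde
Product: 4 4-ethynylfuran-2-carbaldehyde
Conditions: K2CO3 (0.2 equiv), MeOH, 0 °C; used as a solution
Reagents that add atoms: none
Why: Methoxide-catalysed protodesilylation of the alkynylsilane; the aldehyde is untouched at 0 °C, and the volatile product is carried on in solution.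

Step 3
Reactants: 5 2-bromo-1,4-dimethoxybenzene
Product: 6 1-(4-bromo-2,5-dimethoxyphenyl)ethanone
Conditions: AcCl (1.2 equiv), AlCl3 (1.3 equiv), CH2Cl2, 0 °C
Reagents that add atoms: acetyl chloride, CC(=O)Cl
Why: Friedel–Crafts acylation; every free position is ortho to one methoxy group, and attack para to bromine avoids the crowded site between Br and OMe, which gives the 4-bromo-2,5-dimethoxy pattern.

Step 4
Reactants: 6 1-(4-bromo-2,5-dimethoxyphenyl)ethanone
Product: 7 1-(4-bromo-2,5-dihydroxyphenyl)ethanone
Conditions: BBr3 (3.5 equiv), CH2Cl2, −78 °C → rt; H2O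
Reagents that add atoms: none
Why: Lewis-acid cleavage of aryl methyl ethers; both fall, the one ortho to the acetyl group fastest through chelation, and the hydroxyl ortho to bromine is the one needed for ring closure.

Step 5
Reactants: 4 4-ethynylfuran-2-carbaldehyde; 7 1-(4-bromo-2,5-dihydroxyphenyl)ethanone
Product: 9 4-(6-acetyl-5-hydroxy-1-benzofuran-2-yl)furan-2-carbaldehyde, via alkynylphenol 8 (not isolated)
Conditions: PdCl2(PPh3)2 (5 mol%), CuI (10 mol%), Et3N, DMF, 80 °C, Ar
Reagents that add atoms: none
Why: Sonogashira coupling at the C–Br bond para to the acetyl group, then 5-endo-dig addition of the ortho hydroxyl to the alkyne (domino benzofuran synthesis). Only the hydroxyl next to the alkyne can close; the other, hydrogen-bonded to the acetyl group, ends as the 5-OH beside the 6-acetyl group.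

Step 6
Reactants: 9 4-(6-acetyl-5-hydroxy-1-benzofuran-2-yl)furan-2-carbaldehyde
Product: 10 4-[6-acetyl-5-(TBSO)-1-benzofuran-2-yl]furan-2-carbaldehyde
Conditions: TBSCl, imidazole, DMAP (cat.), DMF, 40 °C
Reagents that add atoms: tert-butyl(chloro)dimethylsilane, CC(C)(C)[Si](C)(C)Cl
Why: Phenol silylation; it masks the chelating ortho-hydroxy ketone, which would otherwise bind zinc in step 8 and vanadium in step 9.

Step 7
Reactants: 11 4-bromo-2-methoxyphenol
Product: 12 (4-bromo-2-methoxyphenoxy)(tert-butyl)dimethylsilane
Conditions: TBSCl, imidazole, CH2Cl2, rt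
Reagents that add atoms: tert-butyl(chloro)dimethylsilane, CC(C)(C)[Si](C)(C)Cl
Why: Phenol silylation; bromine is para to the silyloxy group, so the aryl metal made from it cannot undergo silyl migration from oxygen to carbon.

Step 8
Reactants: 12 (4-bromo-2-methoxyphenoxy)(tert-butyl)dimethylsilane; 10 4-[6-acetyl-5-(TBSO)-1-benzofuran-2-yl]furan-2-carbaldehyde
Product: 15 (S)-{4-[6-acetyl-5-(TBSO)-1-benzofuran-2-yl]furan-2-yl}[4-(TBSO)-3-methoxyphenyl]methanol, via aryllithium 13 (not isolated), via arylbutylzinc 14 (not isolated)
Conditions: 12 (2 equiv), n-BuLi, t-BuOMe, −78 °C; ZnCl2; n-BuLi, −78 → 0 °C; N,N,N',N'-tetraethylethylenediamine; toluene; (−)-MIB (10 mol%); 10, 0 °C; aq. NH4Cl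
Reagents that add atoms: none
Why: Amino-alcohol-catalysed enantioselective addition of an aryl(alkyl)zinc to an aldehyde, after Br–Li exchange and transmetalation; the aryl group transfers in preference to butyl, the diamine binds LiCl so that the racemic background reaction is suppressed, and the aryl methyl ketone is inert to the zinc reagent. Si-face delivery under (−)-MIB gives the (S)-carbinol.

Step 9
Reactants: 15 (S)-{4-[6-acetyl-5-(TBSO)-1-benzofuran-2-yl]furan-2-yl}[4-(TBSO)-3-methoxyphenyl]methanol
Product: 17 (2S)-5-[6-acetyl-5-(TBSO)-1-benzofuran-2-yl]-2-[4-(TBSO)-3-methoxyphenyl]-6-hydroxy-2H-pyran-3(6H)-one as a mixture of C6 anomers, via Z-enedione 16 (not isolated)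
Conditions: VO(acac)2 (10 mol%), t-BuOOH (1.5 equiv, in decane), CH2Cl2, 0 °C → rt
Reagents that add atoms: tert-butyl hydroperoxide, CC(C)(C)OO
Why: Achmatowicz rearrangement in its vanadium-catalysed form. The peroxide oxidises VO(acac)2 (tetravalent vanadium) to a pentavalent alkylperoxo species that binds the carbinol as its alkoxide and delivers oxygen to the adjacent furan C2=C3 bond. The oxidised furan opens to the Z-configured keto-enal 16, in which the old furan C2 is a ketone and the old furan C5 an aldehyde held cis to it. The carbinol oxygen then adds to the aldehyde carbon (6-exo-trig hemiacetalisation), forming O1–C6 and the pyranone ring. No bond to the carbinol carbon is broken, so it becomes C2 with its configuration unchanged; the descriptor stays (S) only because C3 now outranks the aryl group. C6 is a new stereocentre under anomeric equilibrium (hydroxyl axial, trans to the C2 aryl group favoured), but it is erased in step 16. The selectivity needed is oxidation of this furan and not of the benzofuran or the silyloxyarenes; it is secured because the oxidant is delivered from the metal bound to the carbinol oxygen, and because a furan is the most easily oxidised of these rings.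

Step 10
Reactants: 17 (2S)-5-[6-acetyl-5-(TBSO)-1-benzofuran-2-yl]-2-[4-(TBSO)-3-methoxyphenyl]-6-hydroxy-2H-pyran-3(6H)-one
Product: 18 (2S)-5-[6-acetyl-5-(TBSO)-1-benzofuran-2-yl]-2-[4-(TBSO)-3-methoxyphenyl]-6-methoxy-2H-pyran-3(6H)-one
Conditions: MeOH (20 equiv), camphorsulfonic acid (10 mol%), CH2Cl2, 0 °C → rt
Reagents that add atoms: methanol, CO
Why: Acid-catalysed acetalisation of the lactol through the ring oxocarbenium ion (Fischer-type glycosidation). The medium is not basic and the C3 carbonyl disfavours ionisation at C2, so C2 is safe; aryl silyl ethers tolerate these conditions.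

Step 11
Reactants: 18 (2S)-5-[6-acetyl-5-(TBSO)-1-benzofuran-2-yl]-2-[4-(TBSO)-3-methoxyphenyl]-6-methoxy-2H-pyran-3(6H)-one
Product: 19 (2S)-5-[6-acetyl-5-(TBSO)-1-benzofuran-2-yl]-2-[4-(TBSO)-3-methoxyphenyl]-6-methoxyoxan-3-one
Conditions: [(Ph3P)CuH]6 (0.4 equiv), H2O (3 equiv), degassed toluene, rt
Reagents that add atoms: none
Why: Copper hydride conjugate reduction; hydride goes to C5 and the copper enolate, which lies on the C4 side and away from C2, is protonated at C4. Neither ketone is reduced and no base reaches the acidic C2–H; the C5 centre forms as a mixture and is erased later.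

Step 12
Reactants: 19 (2S)-5-[6-acetyl-5-(TBSO)-1-benzofuran-2-yl]-2-[4-(TBSO)-3-methoxyphenyl]-6-methoxyoxan-3-one
Product: 20 (2S)-5-[6-acetyl-5-(TBSO)-1-benzofuran-2-yl]-2-[4-(TBSO)-3-methoxyphenyl]-6-methoxy-3-(methoxymethylidene)oxane as an E/Z mixture
Conditions: MeOCH2PPh3Cl (1.6 equiv), KN(SiMe3)2 (1.5 equiv), THF, 0 °C; then 19, −78 → −20 °C
Reagents that add atoms: (methoxymethyl)triphenylphosphonium chloride, COC[P+](c1ccccc1)(c1ccccc1)c1ccccc1.[Cl-]
Why: Wittig olefination with the methoxymethylene ylide; the ring ketone, activated by the alpha oxygen, should react far faster than the conjugated aryl methyl ketone flanked by a silyloxy group. The ylide is pre-formed with a deficit of base and met at low temperature so that carbonyl addition outruns deprotonation at C2.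

Step 13
Reactants: 20 (2S)-5-[6-acetyl-5-(TBSO)-1-benzofuran-2-yl]-2-[4-(TBSO)-3-methoxyphenyl]-6-methoxy-3-(methoxymethylidene)oxane
Product: 22 (2R,3R)-5-[6-acetyl-5-(TBSO)-1-benzofuran-2-yl]-2-[4-(TBSO)-3-methoxyphenyl]-6-methoxyoxane-3-carbaldehyde (2,3-trans), via aldehyde epimer mixture 21 (not isolated)
Conditions: Hg(OAc)2 (1.2 equiv), THF/H2O (10:1), 0 °C; aq. KI; then DBU (0.1 equiv), dry CH2Cl2, 0 °C → rt
Reagents that add atoms: water, O
Why: Mercury-assisted hydrolysis of the enol ether (oxymercuration, loss of methanol, iodide-induced demercuration) frees the aldehyde without acid and so spares the C6 acetal and the silyl ethers. Catalytic DBU then equilibrates C3 through the enolate to the isomer with aryl and formyl groups both equatorial. Expulsion of the ring alkoxide from an aldehyde enolate is slow next to reprotonation, as with other alpha-branched beta-alkoxy aldehydes, so the ring should stay closed.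

Step 14
Reactants: 22 (2R,3R)-5-[6-acetyl-5-(TBSO)-1-benzofuran-2-yl]-2-[4-(TBSO)-3-methoxyphenyl]-6-methoxyoxane-3-carbaldehyde
Product: 23 {(2R,3S)-5-[6-acetyl-5-(TBSO)-1-benzofuran-2-yl]-2-[4-(TBSO)-3-methoxyphenyl]-6-methoxyoxan-3-yl}methanol
Conditions: NaBH4 (1.0 equiv), EtOH/CH2Cl2 (1:3), −78 °C
Reagents that add atoms: none
Why: Chemoselective borohydride reduction; at −78 °C an aliphatic aldehyde is reduced much faster than a conjugated, ortho-substituted aryl ketone. The descriptor at C3 changes only because the priorities change.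

Step 15
Reactants: 23 {(2R,3S)-5-[6-acetyl-5-(TBSO)-1-benzofuran-2-yl]-2-[4-(TBSO)-3-methoxyphenyl]-6-methoxyoxan-3-yl}methanol
Product: 24 {(2R,3S)-5-[6-acetyl-5-(TBSO)-1-benzofuran-2-yl]-2-[4-(TBSO)-3-methoxyphenyl]-6-methoxyoxan-3-yl}methyl acetate
Conditions: Ac2O, pyridine, DMAP (cat.), CH2Cl2, 0 °C
Reagents that add atoms: acetic anhydride, CC(=O)OC(C)=O
Why: Acylation of the primary alcohol; it comes before the elimination because a free hydroxymethyl group would trap the C6 oxocarbenium ion as a bridged acetal.

Step 16
Reactants: 24 {(2R,3S)-5-[6-acetyl-5-(TBSO)-1-benzofuran-2-yl]-2-[4-(TBSO)-3-methoxyphenyl]-6-methoxyoxan-3-yl}methyl acetate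
Product: 25 {(2R,3S)-5-[6-acetyl-5-(TBSO)-1-benzofuran-2-yl]-2-[4-(TBSO)-3-methoxyphenyl]-3,4-dihydro-2H-pyran-3-yl}methyl acetate
Conditions: pyridinium p-toluenesulfonate (0.2 equiv), toluene, 90 °C, 5 Å molecular sieves
Reagents that add atoms: none
Why: Acid-catalysed conversion of an acetal into an enol ether (loss of methanol through the ring oxocarbenium ion, then loss of the C5 proton). Only C5 has a hydrogen next to C6, the new double bond is conjugated with the benzofuran, and the sieves remove methanol.

Step 17
Reactants: 25 {(2R,3S)-5-[6-acetyl-5-(TBSO)-1-benzofuran-2-yl]-2-[4-(TBSO)-3-methoxyphenyl]-3,4-dihydro-2H-pyran-3-yl}methyl acetate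
Product: 26 propolis-benzofuran A, {(2R,3S)-5-(6-acetyl-5-hydroxy-1-benzofuran-2-yl)-2-(4-hydroxy-3-methoxyphenyl)-3,4-dihydro-2H-pyran-3-yl}methyl acetate
Conditions: Bu4NF (2.5 equiv), AcOH (2.5 equiv), THF, 0 °C
Reagents that add atoms: none
Why: Fluoride cleavage of both aryl silyl ethers; the acetic acid buffer keeps the phenols protonated, so the acetate is not attacked and no phenoxide para to C2 can open the C2–O1 bond through a quinone methide.

## Compound list

1 | 4-bromofuran-2-carbaldehyde | O=Cc1cc(Br)co1 | starting material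
2 | ethynyltrimethylsilane | C#C[Si](C)(C)C | starting material
3 | 4-[(trimethylsilyl)ethynyl]furan-2-carbaldehyde | O=Cc1cc(C#C[Si](C)(C)C)co1 | intermediate
4 | 4-ethynylfuran-2-carbaldehyde | O=Cc1cc(C#C)co1 | intermediate
5 | 2-bromo-1,4-dimethoxybenzene | COc1ccc(OC)c(Br)c1 | starting material
6 | 1-(4-bromo-2,5-dimethoxyphenyl)ethanone | CC(=O)c1cc(OC)c(Br)cc1OC | intermediate
7 | 1-(4-bromo-2,5-dihydroxyphenyl)ethanone | CC(=O)c1cc(O)c(Br)cc1O | intermediate
8 | 4-[(4-acetyl-2,5-dihydroxyphenyl)ethynyl]furan-2-carbaldehyde (not isolated) | CC(=O)c1cc(O)c(C#Cc2coc(C=O)c2)cc1O | intermediate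
9 | 4-(6-acetyl-5-hydroxy-1-benzofuran-2-yl)furan-2-carbaldehyde | CC(=O)c1cc2oc(-c3coc(C=O)c3)cc2cc1O | intermediate
10 | 4-[6-acetyl-5-(tert-butyldimethylsilyloxy)-1-benzofuran-2-yl]furan-2-carbaldehyde | CC(=O)c1cc2oc(-c3coc(C=O)c3)cc2cc1O[Si](C)(C)C(C)(C)C | intermediate
11 | 4-bromo-2-methoxyphenol | COc1cc(Br)ccc1O | starting material
12 | (4-bromo-2-methoxyphenoxy)(tert-butyl)dimethylsilane | COc1cc(Br)ccc1O[Si](C)(C)C(C)(C)C | intermediate
13 | [4-(tert-butyldimethylsilyloxy)-3-methoxyphenyl]lithium (not isolated) | [Li]c1ccc(O[Si](C)(C)C(C)(C)C)c(OC)c1 | intermediate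
14 | butyl[4-(tert-butyldimethylsilyloxy)-3-methoxyphenyl]zinc (not isolated) | CCCC[Zn]c1ccc(O[Si](C)(C)C(C)(C)C)c(OC)c1 | intermediate
15 | (S)-{4-[6-acetyl-5-(tert-butyldimethylsilyloxy)-1-benzofuran-2-yl]furan-2-yl}[4-(tert-butyldimethylsilyloxy)-3-methoxyphenyl]methanol | COc1cc([C@H](O)c2cc(-c3cc4cc(O[Si](C)(C)C(C)(C)C)c(C(C)=O)cc4o3)co2)ccc1O[Si](C)(C)C(C)(C)C | intermediate
16 | (2Z,5S)-2-[6-acetyl-5-(tert-butyldimethylsilyloxy)-1-benzofuran-2-yl]-5-[4-(tert-butyldimethylsilyloxy)-3-methoxyphenyl]-5-hydroxy-4-oxopent-2-enal (not isolated) | COc1cc([C@H](O)C(=O)/C=C(\C=O)c2cc3cc(O[Si](C)(C)C(C)(C)C)c(C(C)=O)cc3o2)ccc1O[Si](C)(C)C(C)(C)C | intermediate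
17 | (2S)-5-[6-acetyl-5-(tert-butyldimethylsilyloxy)-1-benzofuran-2-yl]-2-[4-(tert-butyldimethylsilyloxy)-3-methoxyphenyl]-6-hydroxy-2H-pyran-3(6H)-one, C6 anomers | COc1cc([C@@H]2OC(O)C(c3cc4cc(O[Si](C)(C)C(C)(C)C)c(C(C)=O)cc4o3)=CC2=O)ccc1O[Si](C)(C)C(C)(C)C | intermediate
18 | (2S)-5-[6-acetyl-5-(tert-butyldimethylsilyloxy)-1-benzofuran-2-yl]-2-[4-(tert-butyldimethylsilyloxy)-3-methoxyphenyl]-6-methoxy-2H-pyran-3(6H)-one, C6 anomers | COc1cc([C@@H]2OC(OC)C(c3cc4cc(O[Si](C)(C)C(C)(C)C)c(C(C)=O)cc4o3)=CC2=O)ccc1O[Si](C)(C)C(C)(C)C | intermediate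
19 | (2S)-5-[6-acetyl-5-(tert-butyldimethylsilyloxy)-1-benzofuran-2-yl]-2-[4-(tert-butyldimethylsilyloxy)-3-methoxyphenyl]-6-methoxyoxan-3-one, mixture at C5 and C6 | COc1cc([C@@H]2OC(OC)C(c3cc4cc(O[Si](C)(C)C(C)(C)C)c(C(C)=O)cc4o3)CC2=O)ccc1O[Si](C)(C)C(C)(C)C | intermediate
20 | (2S)-5-[6-acetyl-5-(tert-butyldimethylsilyloxy)-1-benzofuran-2-yl]-2-[4-(tert-butyldimethylsilyloxy)-3-methoxyphenyl]-6-methoxy-3-(methoxymethylidene)oxane, E/Z mixture | COc1cc([C@@H]2OC(OC)C(c3cc4cc(O[Si](C)(C)C(C)(C)C)c(C(C)=O)cc4o3)CC2=COC)ccc1O[Si](C)(C)C(C)(C)C | intermediate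
21 | (2R)-5-[6-acetyl-5-(tert-butyldimethylsilyloxy)-1-benzofuran-2-yl]-2-[4-(tert-butyldimethylsilyloxy)-3-methoxyphenyl]-6-methoxyoxane-3-carbaldehyde, both C3 epimers (not isolated) | COc1cc([C@@H]2OC(OC)C(c3cc4cc(O[Si](C)(C)C(C)(C)C)c(C(C)=O)cc4o3)CC2C=O)ccc1O[Si](C)(C)C(C)(C)C | intermediate
22 | (2R,3R)-5-[6-acetyl-5-(tert-butyldimethylsilyloxy)-1-benzofuran-2-yl]-2-[4-(tert-butyldimethylsilyloxy)-3-methoxyphenyl]-6-methoxyoxane-3-carbaldehyde (2,3-trans) | COc1cc([C@@H]2OC(OC)C(c3cc4cc(O[Si](C)(C)C(C)(C)C)c(C(C)=O)cc4o3)C[C@H]2C=O)ccc1O[Si](C)(C)C(C)(C)C | intermediate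
23 | {(2R,3S)-5-[6-acetyl-5-(tert-butyldimethylsilyloxy)-1-benzofuran-2-yl]-2-[4-(tert-butyldimethylsilyloxy)-3-methoxyphenyl]-6-methoxyoxan-3-yl}methanol | COc1cc([C@@H]2OC(OC)C(c3cc4cc(O[Si](C)(C)C(C)(C)C)c(C(C)=O)cc4o3)C[C@H]2CO)ccc1O[Si](C)(C)C(C)(C)C | intermediate
24 | {(2R,3S)-5-[6-acetyl-5-(tert-butyldimethylsilyloxy)-1-benzofuran-2-yl]-2-[4-(tert-butyldimethylsilyloxy)-3-methoxyphenyl]-6-methoxyoxan-3-yl}methyl acetate | COc1cc([C@@H]2OC(OC)C(c3cc4cc(O[Si](C)(C)C(C)(C)C)c(C(C)=O)cc4o3)C[C@H]2COC(C)=O)ccc1O[Si](C)(C)C(C)(C)C | intermediate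
25 | {(2R,3S)-5-[6-acetyl-5-(tert-butyldimethylsilyloxy)-1-benzofuran-2-yl]-2-[4-(tert-butyldimethylsilyloxy)-3-methoxyphenyl]-3,4-dihydro-2H-pyran-3-yl}methyl acetate | COc1cc([C@@H]2OC=C(c3cc4cc(O[Si](C)(C)C(C)(C)C)c(C(C)=O)cc4o3)C[C@H]2COC(C)=O)ccc1O[Si](C)(C)C(C)(C)C | intermediate
26 | propolis-benzofuran A, {(2R,3S)-5-(6-acetyl-5-hydroxy-1-benzofuran-2-yl)-2-(4-hydroxy-3-methoxyphenyl)-3,4-dihydro-2H-pyran-3-yl}methyl acetate | COc1cc([C@@H]2OC=C(c3cc4cc(O)c(C(C)=O)cc4o3)C[C@H]2COC(C)=O)ccc1O | target

## Step count and least certain steps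

Total: 17 steps. Longest linear sequence: 14 steps (from 1 through steps 1, 2, 5, 6, 8 and 9 to 17; the same length from 5 through steps 3 and 4).

Step 9 (key step). The carbinol is benzylic to both a furan and a para-silyloxyarene, so the most likely failure is ionisation at the Lewis-acidic vanadium centre, with loss of configuration or ether formation; unselective oxidation of the benzofuran is the second. Fallback: from 15, dye-sensitised photo-oxygenation (O2, tetraphenylporphyrin, light, CH2Cl2, −78 °C) adds singlet oxygen across the furan to give the furan endoperoxide F1. Reduction with dimethyl sulfide turns it into enedione 16, which closes to 17. This oxidant is neutral, needs no metal, and reacts with furans far faster than with benzofurans.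

Step 12. The ylide may act as a base at C2, which is alpha to the ketone, benzylic and oxygen-bearing, and so erode the enantiomeric purity; it may also olefinate the acetyl group. Fallback: from 19, non-basic methylenation with Zn, CH2Br2 and TiCl4 gives the 3-methylene compound F2. Hydroboration with catecholborane and RhCl(PPh3)3, which leaves ketones alone, followed by NaBO3 gives the hydroxymethyl compound F3 as a mixture of C3 epimers. Dess–Martin periodinane oxidises F3 to the aldehyde mixture 21, where the route is rejoined before the equilibration.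

Step 13. The C3 enolate may expel the ring oxygen (beta-elimination with ring opening, made irreversible by collapse of the C6 hemiacetal oxide), or the equilibrium may leave too much cis isomer. Fallback: from 20, the equilibration is moved to the acid side. Camphorsulfonic acid in methanol at 50 °C gives the bis-acetal F4, whose C3 centre equilibrates to trans through reversible loss and re-addition of methanol, without an enolate. Aqueous HCl in THF then opens both acetals to the lactol aldehyde F5. NaBH4 at −78 °C reduces the free aldehyde to the lactol alcohol F6, and acetic anhydride in pyridine gives the diacetate F7. The elimination conditions of step 16, now losing acetic acid, return the route at 25.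

Step 8. Facial selectivity may be poor, because the furan oxygen can bind zinc and any LiCl left free drives a racemic background reaction. Fallback: from 10 and 14, addition without the chiral ligand gives the racemic carbinol F8. Oxidative kinetic resolution with Ti(OiPr)4, L-(+)-diisopropyl tartrate and t-BuOOH is expected to oxidise the (S)-enantiomer faster, as it does for (S)-2-furylalkanols, and to carry it directly to 17. The (R)-carbinol F9 is left behind and removed. The route is rejoined at 17.

Step 16. Hot acid may ionise the electron-rich benzylic C2–O1 bond, or the elimination may stall at the acetal. Fallback: from 24, aqueous acetic acid in THF hydrolyses the acetal to the lactol F10. Methanesulfonyl chloride and Et3N at 0 °C convert the anomeric hydroxyl into a leaving group that is lost under base with the C5 proton, giving 25 without heat or acid.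

## Further compounds

F1 | step 9 | furan 2,5-endoperoxide of 15 (2,3,7-trioxabicyclo[2.2.1]hept-5-ene with the carbinol on C1 and the benzofuran on C5) | COc1cc([C@H](O)C23OOC(O2)C(c2cc4cc(O[Si](C)(C)C(C)(C)C)c(C(C)=O)cc4o2)=C3)ccc1O[Si](C)(C)C(C)(C)C
F2 | step 12 | 3-methylene analogue of 19 (C3=CH2 in place of C3=O, C2 as in 19) | COc1cc([C@@H]2OC(OC)C(c3cc4cc(O[Si](C)(C)C(C)(C)C)c(C(C)=O)cc4o3)CC2=C)ccc1O[Si](C)(C)C(C)(C)C
F3 | step 12 | 3-(hydroxymethyl) compound, both C3 epimers of 23 | COc1cc([C@@H]2OC(OC)C(c3cc4cc(O[Si](C)(C)C(C)(C)C)c(C(C)=O)cc4o3)CC2CO)ccc1O[Si](C)(C)C(C)(C)C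
F4 | step 13 | 2,3-trans 3-(dimethoxymethyl)-6-methoxyoxane (dimethyl acetal of 22) | COc1cc([C@@H]2OC(OC)C(c3cc4cc(O[Si](C)(C)C(C)(C)C)c(C(C)=O)cc4o3)C[C@H]2C(OC)OC)ccc1O[Si](C)(C)C(C)(C)C
F5 | step 13 | 2,3-trans 6-hydroxyoxane-3-carbaldehyde (lactol aldehyde) | COc1cc([C@@H]2OC(O)C(c3cc4cc(O[Si](C)(C)C(C)(C)C)c(C(C)=O)cc4o3)C[C@H]2C=O)ccc1O[Si](C)(C)C(C)(C)C
F6 | step 13 | 2,3-trans 3-(hydroxymethyl)oxan-6-ol (lactol alcohol) | COc1cc([C@@H]2OC(O)C(c3cc4cc(O[Si](C)(C)C(C)(C)C)c(C(C)=O)cc4o3)C[C@H]2CO)ccc1O[Si](C)(C)C(C)(C)C
F7 | step 13 | 2,3-trans 6-acetoxy-3-(acetoxymethyl)oxane (diacetate) | COc1cc([C@@H]2OC(OC(C)=O)C(c3cc4cc(O[Si](C)(C)C(C)(C)C)c(C(C)=O)cc4o3)C[C@H]2COC(C)=O)ccc1O[Si](C)(C)C(C)(C)C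
F8 | step 8 | racemic carbinol (racemate of 15) | COc1cc(C(O)c2cc(-c3cc4cc(O[Si](C)(C)C(C)(C)C)c(C(C)=O)cc4o3)co2)ccc1O[Si](C)(C)C(C)(C)C
F9 | step 8 | (R)-carbinol (enantiomer of 15) | COc1cc([C@@H](O)c2cc(-c3cc4cc(O[Si](C)(C)C(C)(C)C)c(C(C)=O)cc4o3)co2)ccc1O[Si](C)(C)C(C)(C)C
F10 | step 16 | 6-hydroxy analogue of 24 (lactol acetate) | COc1cc([C@@H]2OC(O)C(c3cc4cc(O[Si](C)(C)C(C)(C)C)c(C(C)=O)cc4o3)C[C@H]2COC(C)=O)ccc1O[Si](C)(C)C(C)(C)C
A1 | alternative 1 | propolis-benzofuran A silylated on the guaiacyl oxygen, {(2R,3S)-5-(6-acetyl-5-hydroxy-1-benzofuran-2-yl)-2-[4-(tert-butyldimethylsilyloxy)-3-methoxyphenyl]-3,4-dihydro-2H-pyran-3-yl}methyl acetate | COc1cc([C@@H]2OC=C(c3cc4cc(O)c(C(C)=O)cc4o3)C[C@H]2COC(C)=O)ccc1O[Si](C)(C)C(C)(C)C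
A2 | alternative 1 | [4-acetyl-5-hydroxy-2-({(2R,3S)-3-(acetoxymethyl)-2-[4-(tert-butyldimethylsilyloxy)-3-methoxyphenyl]-3,4-dihydro-2H-pyran-5-carbonyl}oxy)benzyl]triphenylphosphonium bromide | COc1cc([C@@H]2OC=C(C(=O)Oc3cc(C(C)=O)c(O)cc3C[P+](c3ccccc3)(c3ccccc3)c3ccccc3)C[C@H]2COC(C)=O)ccc1O[Si](C)(C)C(C)(C)C.[Br-]
A3 | alternative 2 | sodium {(2R,3S)-5-[6-acetyl-5-(tert-butyldimethylsilyloxy)-1-benzofuran-2-yl]-2-[4-(tert-butyldimethylsilyloxy)-3-methoxyphenyl]-6-oxooxan-3-yl}methyl sulfate | COc1cc([C@@H]2OC(=O)C(c3cc4cc(O[Si](C)(C)C(C)(C)C)c(C(C)=O)cc4o3)C[C@H]2COS(=O)(=O)[O-])ccc1O[Si](C)(C)C(C)(C)C.[Na+]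
A4 | alternative 2 | (R)-[4-(tert-butyldimethylsilyloxy)-3-methoxyphenyl](2,2-dioxo-1,3,2-dioxathian-5-yl)methyl 2-[6-acetyl-5-(tert-butyldimethylsilyloxy)-1-benzofuran-2-yl]acetate | COc1cc([C@H](OC(=O)Cc2cc3cc(O[Si](C)(C)C(C)(C)C)c(C(C)=O)cc3o2)C2COS(=O)(=O)OC2)ccc1O[Si](C)(C)C(C)(C)C
A5 | alternative 3 | {(2R,3S)-5-(6-acetyl-5-hydroxy-1-benzofuran-2-yl)-6-hydroxy-2-(4-hydroxy-3-methoxyphenyl)oxan-3-yl}methyl acetate | COc1cc([C@@H]2OC(O)C(c3cc4cc(O)c(C(C)=O)cc4o3)C[C@H]2COC(C)=O)ccc1O
A6 | alternative 3 | (2S,3E)-4-(6-acetyl-5-hydroxy-1-benzofuran-2-yl)-2-[(R)-hydroxy(4-hydroxy-3-methoxyphenyl)methyl]but-3-en-1-yl acetate | COc1cc([C@H](O)[C@H](COC(C)=O)/C=C/c2cc3cc(O)c(C(C)=O)cc3o2)ccc1O
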